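**Retrosynthetic overview**

- 25 ⇐ 24 (BBr3 cleavage of seven alkyl ethers) ⇐ arylsilane 23 (ipso-bromodesilylation). The plan rests on C4 of ring C: this bromine-bearing carbon lies between the hydroxyl carbons C3 and C5 and para to the ether carbon C1, and direct bromination cannot tell it from the equally oxygen-activated C–H positions of rings A and B, so silicon is placed there first.
- Ring C ⇐ cyclobutenone 16 + silyl ynol ether 17 (benzannulation, two new C–C bonds). The ynol ether supplies C4 (Si) and C5 (OEt); the cyclobutenone supplies C6, C1, C2 and C3 and already carries the hindered B–C ether oxygen.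
- 16 ⇐ aryl ethynyl ether 13 + ketene ([2+2]); 13 ⇐ phenol 7 + trichloroethylene.
- 7 ⇐ phenol 4 (ring B, from syringaldehyde by benzylation and Baeyer–Villiger oxidation) + 2-iodo-1,3,5-trimethoxybenzene 5 (ring A), by Ullmann coupling.
- Ring order: rings A and B are bought and joined first; ring C is the only ring formed, and it is formed last.

Key step: step 8

Remarks on the chemistry: the target has no stereocentre, so only regiochemistry has to be controlled. Ketene is used as the preformed gas, because generating the parent ketene in the flask from an acyl chloride and an amine mainly leads to ketene dimers.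

**Route**

Step 1
Reactants: 1 syringaldehyde (4-hydroxy-3,5-dimethoxybenzaldehyde)
Product: 2 4-(benzyloxy)-3,5-dimethoxybenzaldehyde
Conditions: BnBr, K2CO3, DMF, 60 °C
Reagents that add atoms: benzyl bromide, BrCc1ccccc1
Why: Williamson etherification of the phenoxide should proceed cleanly, and benzyl is chosen because it survives peracid, copper catalysis and base and is later removed by neutral hydrogenolysis.

Step 2
Reactants: 2 4-(benzyloxy)-3,5-dimethoxybenzaldehyde
Product: 4 4-(benzyloxy)-3,5-dimethoxyphenol, via aryl formate 3 (not isolated)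
Conditions: mCPBA, CH2Cl2, 0 °C → rt; then K2CO3 (cat.), MeOH, rt
Reagents that add atoms: mCPBA (3-chloroperoxybenzoic acid), OOC(=O)c1cccc(Cl)c1
Why: Baeyer–Villiger (Dakin-type) oxidation, in which the electron-rich aryl group migrates in the Criegee intermediate to give formate 3, which mild methanolysis should convert into the phenol.

Step 3
Reactants: 4 4-(benzyloxy)-3,5-dimethoxyphenol; 5 2-iodo-1,3,5-trimethoxybenzene
Product: 6 2-(benzyloxy)-1,3-dimethoxy-5-(2,4,6-trimethoxyphenoxy)benzene
Conditions: CuI (10 mol %), N,N-dimethylglycine·HCl (30 mol %), Cs2CO3, 1,4-dioxane, 100 °C, Ar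
Reagents that add atoms: none
Why: Ullmann-type copper-catalysed diaryl ether synthesis with an amino acid ligand, in which the phenol is unhindered and the two methoxy groups flanking iodine are small, a class of coupling long used for polymethoxylated diaryl ethers.

Step 4
Reactants: 6 2-(benzyloxy)-1,3-dimethoxy-5-(2,4,6-trimethoxyphenoxy)benzene
Product: 7 2,6-dimethoxy-4-(2,4,6-trimethoxyphenoxy)phenol
Conditions: H2 (1 atm), 10% Pd/C, EtOAc–MeOH, rt
Reagents that add atoms: none
Why: Catalytic hydrogenolysis of the benzyl ether, to which methyl and diaryl ethers are inert and which meets no halogen at this stage.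

Step 5
Reactants: 7 2,6-dimethoxy-4-(2,4,6-trimethoxyphenoxy)phenol; 8 trichloroethylene
Product: 10 2-{[(E)-1,2-dichloroethenyl]oxy}-1,3-dimethoxy-5-(2,4,6-trimethoxyphenoxy)benzene, via dichloroacetylene 9 (not isolated)
Conditions: K2CO3, DMF, 70 °C
Reagents that add atoms: none
Why: Base-mediated O-vinylation of a phenol with trichloroethylene, that is anti addition of the phenoxide and a proton across dichloroacetylene 9 formed by dehydrochlorination, is the standard entry to aryl (E)-1,2-dichlorovinyl ethers, and the alkene geometry is of no consequence because both vinylic chlorines are removed in the next step.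

Step 6
Reactants: 10 2-{[(E)-1,2-dichloroethenyl]oxy}-1,3-dimethoxy-5-(2,4,6-trimethoxyphenoxy)benzene
Product: 13 2-(ethynyloxy)-1,3-dimethoxy-5-(2,4,6-trimethoxyphenoxy)benzene, via chloroethynyl ether 11 (not isolated), via lithium acetylide 12 (not isolated)
Conditions: n-BuLi (2.2 equiv), THF, −78 → −40 °C; then MeOH, −78 °C
Reagents that add atoms: none
Why: Ynol ether synthesis from a 1,2-dichlorovinyl ether, in which vinylic deprotonation and loss of LiCl give 11, chlorine–lithium exchange gives 12 and cold protonation gives the terminal ynol ether, all of which should outrun ortho-lithiation of the methoxyarene rings at −78 °C.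

Step 7
Reactants: 13 2-(ethynyloxy)-1,3-dimethoxy-5-(2,4,6-trimethoxyphenoxy)benzene; 14 acetone (ketene source)
Product: 16 3-[2,6-dimethoxy-4-(2,4,6-trimethoxyphenoxy)phenoxy]cyclobut-2-en-1-one, via ketene 15 (not isolated)
Conditions: ketene gas (acetone cracked over a glowing filament in a ketene lamp) passed into 13, CH2Cl2, 0 °C → rt
Reagents that add atoms: none
Why: Thermal [2+2] cycloaddition of ketene with an ynol ether, the reaction by which 3-alkoxycyclobutenones are made, in which the nucleophilic terminal alkyne carbon bonds to the ketene carbonyl carbon so that the aryloxy group ends on C3 of the cyclobutenone.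

Step 8
Reactants: 16 3-[2,6-dimethoxy-4-(2,4,6-trimethoxyphenoxy)phenoxy]cyclobut-2-en-1-one; 17 (ethoxyethynyl)trimethylsilane
Product: 22 5-[2,6-dimethoxy-4-(2,4,6-trimethoxyphenoxy)phenoxy]-3-ethoxy-2-(trimethylsilyl)phenol, via vinylketene 18 (not isolated), via silyl vinylcyclobutenone 19 (not isolated), via dienylketene 20 (not isolated), via cyclohexadienone 21 (not isolated)
Conditions: 17 (2.5 equiv), toluene, 85 °C, sealed tube, Ar
Reagents that add atoms: none
Why: Proposed new method: heating should open cyclobutenone 16 by four-electron electrocyclic cleavage of its C1–C4 bond to vinylketene 18, whose ketene carbonyl carbon is attacked by the silicon-bearing, nucleophilic carbon of ynol ether 17 in a regioselective [2+2] cycloaddition to give 4-vinylcyclobutenone 19; a second four-electron opening gives dienylketene 20, which closes ring C by six-electron electrocyclisation (bond from the ketene carbon to the terminal methylene) to dienone 21 and tautomerises to phenol 22. The closest known reaction type is the Danheiser benzannulation of alkyl- and aryl-substituted cyclobutenones with alkoxy- and siloxyalkynes; what is untested is a 3-aryloxy (vinylogous ester) cyclobutenone as the vinylketene source together with a C-silylated ynol ether as the ketenophile. No stereocentre is formed. The selectivity needed is the orientation of the [2+2] step, which the ethoxy oxygen secures by making the silylated carbon the nucleophilic terminus and by stabilising, together with the β-silicon, the positive charge that develops at the ethoxy-bearing carbon, so silicon ends between the new hydroxyl and the ethoxy group and para to the aryloxy group. Both positions ortho to the ether oxygen on ring B carry methoxy groups, so ring B cannot cyclise onto the ketene, and the bath is held below 90 °C because ethyl ynol ethers lose ethylene by retro-ene fragmentation above about 100 °C.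

Step 9
Reactants: 22 5-[2,6-dimethoxy-4-(2,4,6-trimethoxyphenoxy)phenoxy]-3-ethoxy-2-(trimethylsilyl)phenol
Product: 23 {4-[2,6-dimethoxy-4-(2,4,6-trimethoxyphenoxy)phenoxy]-2-ethoxy-6-methoxyphenyl}trimethylsilane
Conditions: MeI, K2CO3, acetone, 40 °C
Reagents that add atoms: iodomethane, CI
Why: Williamson O-methylation under weakly basic, acid-free conditions should leave the labile aryl–silicon bond alone and caps the hydroxyl so that N-bromosuccinimide does not meet an oxidisable free phenol in the next step.

Step 10
Reactants: 23 {4-[2,6-dimethoxy-4-(2,4,6-trimethoxyphenoxy)phenoxy]-2-ethoxy-6-methoxyphenyl}trimethylsilane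
Product: 24 2-bromo-5-[2,6-dimethoxy-4-(2,4,6-trimethoxyphenoxy)phenoxy]-1-ethoxy-3-methoxybenzene
Conditions: NBS (1.0 equiv), NaHCO3, MeCN, −30 → 0 °C, dark
Reagents that add atoms: N-bromosuccinimide, O=C1CCC(=O)N1Br
Why: Electrophilic ipso-bromodesilylation of an arylsilane, in which attack at the silicon-bearing carbon gives a cation stabilised by the β-silicon effect on top of two ortho oxygens and one para oxygen and then loses the silyl group irreversibly, should let one equivalent of NBS react there before the similarly activated C–H positions of rings A, B and C, while bicarbonate removes acid that would cause protodesilylation.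

Step 11
Reactants: 24 2-bromo-5-[2,6-dimethoxy-4-(2,4,6-trimethoxyphenoxy)phenoxy]-1-ethoxy-3-methoxybenzene
Product: 25 2-[4-(4-bromo-3,5-dihydroxyphenoxy)-3,5-dihydroxyphenoxy]benzene-1,3,5-triol
Conditions: BBr3 (12 equiv), CH2Cl2, −78 °C → rt; then H2O, 0 °C, Ar
Reagents that add atoms: none
Why: Lewis acid dealkylation of aryl alkyl ethers with BBr3 (bromide attack on the O-alkyl carbon of each borane–ether adduct) should remove the six methyl groups and the ethyl group, whereas the diaryl ether bonds and the aryl C–Br bond are not cleaved under these conditions.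

**Compound list**

1 | syringaldehyde (4-hydroxy-3,5-dimethoxybenzaldehyde) | COc1cc(C=O)cc(OC)c1O | starting material
2 | 4-(benzyloxy)-3,5-dimethoxybenzaldehyde | COc1cc(C=O)cc(OC)c1OCc1ccccc1 | intermediate
3 | 4-(benzyloxy)-3,5-dimethoxyphenyl formate | COc1cc(OC=O)cc(OC)c1OCc1ccccc1 | intermediate
4 | 4-(benzyloxy)-3,5-dimethoxyphenol | COc1cc(O)cc(OC)c1OCc1ccccc1 | intermediate
5 | 2-iodo-1,3,5-trimethoxybenzene | COc1cc(OC)c(I)c(OC)c1 | starting material
6 | 2-(benzyloxy)-1,3-dimethoxy-5-(2,4,6-trimethoxyphenoxy)benzene | COc1cc(OC)c(Oc2cc(OC)c(OCc3ccccc3)c(OC)c2)c(OC)c1 | intermediate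
7 | 2,6-dimethoxy-4-(2,4,6-trimethoxyphenoxy)phenol | COc1cc(OC)c(Oc2cc(OC)c(O)c(OC)c2)c(OC)c1 | intermediate
8 | trichloroethylene | ClC=C(Cl)Cl | starting material
9 | dichloroacetylene | ClC#CCl | intermediate
10 | 2-{[(E)-1,2-dichloroethenyl]oxy}-1,3-dimethoxy-5-(2,4,6-trimethoxyphenoxy)benzene | COc1cc(Oc2c(OC)cc(OC)cc2OC)cc(OC)c1O/C(Cl)=C\Cl | intermediate
11 | 2-[(chloroethynyl)oxy]-1,3-dimethoxy-5-(2,4,6-trimethoxyphenoxy)benzene | COc1cc(Oc2c(OC)cc(OC)cc2OC)cc(OC)c1OC#CCl | intermediate
12 | lithium 2-[2,6-dimethoxy-4-(2,4,6-trimethoxyphenoxy)phenoxy]ethynide | COc1cc(Oc2c(OC)cc(OC)cc2OC)cc(OC)c1OC#C[Li] | intermediate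
13 | 2-(ethynyloxy)-1,3-dimethoxy-5-(2,4,6-trimethoxyphenoxy)benzene | COc1cc(Oc2c(OC)cc(OC)cc2OC)cc(OC)c1OC#C | intermediate
14 | acetone | CC(C)=O | starting material
15 | ketene | C=C=O | intermediate
16 | 3-[2,6-dimethoxy-4-(2,4,6-trimethoxyphenoxy)phenoxy]cyclobut-2-en-1-one | COc1cc(Oc2c(OC)cc(OC)cc2OC)cc(OC)c1OC1=CC(=O)C1 | intermediate
17 | (ethoxyethynyl)trimethylsilane | CCOC#C[Si](C)(C)C | starting material
18 | 3-[2,6-dimethoxy-4-(2,4,6-trimethoxyphenoxy)phenoxy]buta-1,3-dien-1-one | COc1cc(Oc2c(OC)cc(OC)cc2OC)cc(OC)c1OC(=C)C=C=O | intermediate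
19 | 4-{1-[2,6-dimethoxy-4-(2,4,6-trimethoxyphenoxy)phenoxy]ethenyl}-3-ethoxy-2-(trimethylsilyl)cyclobut-2-en-1-one (racemic) | COc1cc(Oc2c(OC)cc(OC)cc2OC)cc(OC)c1OC(=C)C1C(=O)C([Si](C)(C)C)=C1OCC | intermediate
20 | (3E)-5-[2,6-dimethoxy-4-(2,4,6-trimethoxyphenoxy)phenoxy]-3-ethoxy-2-(trimethylsilyl)hexa-1,3,5-trien-1-one | COc1cc(Oc2c(OC)cc(OC)cc2OC)cc(OC)c1OC(=C)/C=C(OCC)\C([Si](C)(C)C)=C=O | intermediate
21 | 5-[2,6-dimethoxy-4-(2,4,6-trimethoxyphenoxy)phenoxy]-3-ethoxy-2-(trimethylsilyl)cyclohexa-2,4-dien-1-one | CCOC1=C([Si](C)(C)C)C(=O)CC(Oc2c(OC)cc(Oc3c(OC)cc(OC)cc3OC)cc2OC)=C1 | intermediate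
22 | 5-[2,6-dimethoxy-4-(2,4,6-trimethoxyphenoxy)phenoxy]-3-ethoxy-2-(trimethylsilyl)phenol | CCOc1cc(Oc2c(OC)cc(Oc3c(OC)cc(OC)cc3OC)cc2OC)cc(O)c1[Si](C)(C)C | intermediate
23 | {4-[2,6-dimethoxy-4-(2,4,6-trimethoxyphenoxy)phenoxy]-2-ethoxy-6-methoxyphenyl}trimethylsilane | CCOc1cc(Oc2c(OC)cc(Oc3c(OC)cc(OC)cc3OC)cc2OC)cc(OC)c1[Si](C)(C)C | intermediate
24 | 2-bromo-5-[2,6-dimethoxy-4-(2,4,6-trimethoxyphenoxy)phenoxy]-1-ethoxy-3-methoxybenzene | CCOc1cc(Oc2c(OC)cc(Oc3c(OC)cc(OC)cc3OC)cc2OC)cc(OC)c1Br | intermediate
25 | 2-[4-(4-bromo-3,5-dihydroxyphenoxy)-3,5-dihydroxyphenoxy]benzene-1,3,5-triol | Oc1cc(O)c(Oc2cc(O)c(Oc3cc(O)c(Br)c(O)c3)c(O)c2)c(O)c1 | target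

**Step count and risks**

Total step count: 11. Longest linear sequence: 11 steps, from syringaldehyde 1 to 25; compounds 5, 8, 14 and 17 are bought and used as such.

Steps most likely to fail:

1. Step 8 (benzannulation). Three processes may defeat it:
   - Ring opening of the vinylogous-ester cyclobutenone may be slower than retro-ene fragmentation of ynol ether 17 to trimethylsilylketene and ethylene.
   - Vinylketene 18 may oligomerise or acylate the product phenol.
   - The electron-rich aryl–silicon bond may be lost by protodesilylation on acidic silica.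

   Milder remedies inside the step are irradiation at 350 nm at room temperature to open 16 before gentle warming, portionwise addition of 17, and chromatography on triethylamine-washed silica.

   The fallback uses known chemistry only, sets out from phenol 7 and comes back to the route at target 25. Commercial 2-bromo-1,3-dimethoxybenzene (COc1cccc(OC)c1Br) is borylated at C5, its only C–H position not ortho to a substituent, with bis(pinacolato)diboron, [Ir(OMe)(cod)]2 and 4,4′-di-tert-butyl-2,2′-bipyridine in THF at 80 °C. This should give 2-(4-bromo-3,5-dimethoxyphenyl)-4,4,5,5-tetramethyl-1,3,2-dioxaborolane F1. Chan–Lam coupling of F1 with 7 (Cu(OAc)2, pyridine, B(OH)3, 4 Å molecular sieves, MeCN, air, 60 °C) should give 2-bromo-5-[2,6-dimethoxy-4-(2,4,6-trimethoxyphenoxy)phenoxy]-1,3-dimethoxybenzene F2. BBr3 under the conditions of step 11 then cleaves the seven methyl ethers of F2 to 25. In this variant bromine arrives with ring C, at the cost of forming the hindered B–C ether by coupling.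

2. Step 10 (ipso-bromodesilylation). Site selectivity may be lost: electrophilic bromine may be consumed at the C–H positions of rings A and B, each activated by three oxygens, or acid formed in the flask may cause protodesilylation.

   The fallback sets out from silyl phenol 22 and comes back to the route at target 25. Bromination is moved before the methylation, so that the free hydroxyl makes ring C by far the most nucleophilic ring. Amine-mediated ortho-bromination of the phenol (NBS, 1.0 equiv, i-Pr2NH cat., CH2Cl2, −78 °C) directs bromine to the ortho carbon that bears silicon. This should give 2-bromo-5-[2,6-dimethoxy-4-(2,4,6-trimethoxyphenoxy)phenoxy]-3-ethoxyphenol F3, which is taken directly into the BBr3 conditions of step 11 to give 25.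

3. Step 7 (ketene cycloaddition). The aryl ynol ether is less nucleophilic than an alkyl ynol ether, so cycloaddition may be slow enough for ketene dimerisation and polymerisation of 13 to take over, and the vinylogous aryl ester 16 may decompose on isolation.

   The fallback sets out from ynol ether 13 and comes back to the route at cyclobutenone 16. Dichloroketene, generated from trichloroacetyl chloride and Zn–Cu couple in Et2O–DME at room temperature, is a far more reactive ketenophile partner. It should add to 13 to give 4,4-dichloro-3-[2,6-dimethoxy-4-(2,4,6-trimethoxyphenoxy)phenoxy]cyclobut-2-en-1-one F4. Reductive dechlorination with Zn, AcOH and TMEDA in EtOH at 0 °C then gives 16.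

Further compounds
F1 | step 8 | 2-(4-bromo-3,5-dimethoxyphenyl)-4,4,5,5-tetramethyl-1,3,2-dioxaborolane | COc1cc(B2OC(C)(C)C(C)(C)O2)cc(OC)c1Br
F2 | step 8 | 2-bromo-5-[2,6-dimethoxy-4-(2,4,6-trimethoxyphenoxy)phenoxy]-1,3-dimethoxybenzene | COc1cc(Oc2c(OC)cc(Oc3c(OC)cc(OC)cc3OC)cc2OC)cc(OC)c1Br
F3 | step 10 | 2-bromo-5-[2,6-dimethoxy-4-(2,4,6-trimethoxyphenoxy)phenoxy]-3-ethoxyphenol | CCOc1cc(Oc2c(OC)cc(Oc3c(OC)cc(OC)cc3OC)cc2OC)cc(O)c1Br
F4 | step 7 | 4,4-dichloro-3-[2,6-dimethoxy-4-(2,4,6-trimethoxyphenoxy)phenoxy]cyclobut-2-en-1-one | COc1cc(Oc2c(OC)cc(OC)cc2OC)cc(OC)c1OC1=CC(=O)C1(Cl)Cl
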